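**Retrosynthetic overview**

1. Numbering: C1 is the CH2OH carbon, the oxiranes sit at C2–C3 and C6–C7, the alkene is C10=C11, the carbinol is C12, followed by C13, C14 (=CH2) and the isopropyl group. The strategy rests on the C6–C7 oxirane, whose chain carbons C5 and C8 are cis: C5, C6, C7 and C8 are C1, C2, C3 and C4 of 2,3-epoxy-3-methylcyclohexanone, so the six-membered carbocycle enforces the cis oxirane.
2. Key disconnection: the former ring bond C5–C10, cut by ozonolysis of the silyl enol ether to leave a C5 acid and a C10 aldehyde that are extended separately.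
3. Further disconnections (retro order): C12–O silyl ether; C2–C3 oxirane (Sharpless epoxidation); C3–CH3 (enol phosphate plus Me2CuLi); C4–C5 (acetoacetate dianion plus C5 triflate); C12–C13 (asymmetric allylboration with a 2-isopropylallyl unit made from 3-methylbutanal); C10=C11 (Wittig).
4. Ring order: the C6–C7 oxirane is formed first (step 1, on the carbocycle), the carbocycle is opened (step 3), and the C2–C3 oxirane is formed last (step 17).

Key step: step 3

Assumption: the quinine-derived 9-amino-9-deoxy-epi amine salt is taken to give the (1S,6S) epoxide in step 1; if the facial sense is the reverse, the quinidine-derived pseudoenantiomer is used and nothing else changes.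

**Route**

Step 1
Reactants: 1 3-methylcyclohex-2-en-1-one
Product: 2 (1S,6S)-6-methyl-7-oxabicyclo[4.1.0]heptan-2-one
Conditions: 9-amino-9-deoxy-epi-quinine (10 mol%), CF3CO2H (20 mol%), 50% aq. H2O2 (1.5 equiv), 1,4-dioxane, 30 °C
Reagents that add atoms: hydrogen peroxide, OO
Why: Amine-catalysed asymmetric nucleophilic epoxidation (Weitz–Scheffer type) through a chiral iminium ion, in which H2O2 adds to C3 on the face left open by the cinchona amine salt and the resulting enamine closes the oxirane, so that both oxirane stereocentres (target C6 and C7) are set by the catalyst while the ring allows only the cis-fused epoxide.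

Step 2
Reactants: 2 (1S,6S)-6-methyl-7-oxabicyclo[4.1.0]heptan-2-one
Product: 4 trimethyl{[(1S,6S)-6-methyl-7-oxabicyclo[4.1.0]hept-2-en-2-yl]oxy}silane, via lithium enolate 3 (not isolated)
Conditions: LiN(i-Pr)2 (1.1 equiv), THF, −78 °C; Me3SiCl, −78 → 0 °C; pentane, cold aq. NaHCO3 wash
Reagents that add atoms: chlorotrimethylsilane, C[Si](C)(C)Cl
Why: Kinetic enolisation followed by O-silylation, which can only take place towards the CH2 carbon because the other alpha carbon is the oxirane CH and its deprotonation would require a strained oxiranyl anion, so a single silyl enol ether should form and no stereocentre is touched.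

Step 3
Reactants: 4 trimethyl{[(1S,6S)-6-methyl-7-oxabicyclo[4.1.0]hept-2-en-2-yl]oxy}silane
Product: 7 (2S,3S)-3-methyl-3-(3-oxopropyl)oxirane-2-carboxylic acid, via methoxy hydroperoxide silyl ester 5 (not isolated), via silyl ester aldehyde 6 (not isolated)
Conditions: O3, CH2Cl2/MeOH (4:1), −78 °C; Me2S, −78 → 0 °C; cold H2O (pH 4) work-up, crude acid used at once
Reagents that add atoms: ozone, [O-][O+]=O
Why: Ozone adds to the electron-rich enol ether double bond (C5=C10 in target numbering) by 1,3-dipolar cycloaddition, and the primary ozonide cycloreverts to the C5 trimethylsilyl ester and a C10 carbonyl oxide, which methanol traps as hydroperoxide 5 and Me2S reduces to aldehyde 6 before water cleaves the silyl ester. The closest known reaction type is the ozonolysis of a cyclic trimethylsilyl enol ether to an oxo acid, that is, the oxidative cleavage of a cyclic ketone. No ring is closed and no stereocentre is formed, since the step only opens the carbocycle, and the cis oxirane with its two stereocentres (C6 and C7) is carried through because neither oxirane carbon is touched. The step needs regioselective cleavage of C5–C10 and chemoselectivity for the alkene over the oxirane; the first is secured because the enol ether can only lie towards the CH2 carbon, the second because the oxirane offers ozone no pi bond. The two chain ends emerge in different oxidation states (acid at C5, aldehyde at C10), which is what allows them to be extended one after the other. The glycidic acid is kept cold and esterified immediately so that decarboxylative opening of the oxirane cannot set in.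

Step 4
Reactants: 7 (2S,3S)-3-methyl-3-(3-oxopropyl)oxirane-2-carboxylic acid
Product: 8 methyl (2S,3S)-3-methyl-3-(3-oxopropyl)oxirane-2-carboxylate
Conditions: Me3SiCHN2, toluene/MeOH (4:1), 0 °C
Reagents that add atoms: (trimethylsilyl)diazomethane, C[Si](C)(C)C=[N+]=[N-]
Why: Esterification of a carboxylic acid with (trimethylsilyl)diazomethane in methanol, which methylates the carboxylate at 0 °C without added acid or heat and should therefore spare the aldehyde and the oxirane.

Step 5
Reactants: 8 methyl (2S,3S)-3-methyl-3-(3-oxopropyl)oxirane-2-carboxylate; 9 2-(triphenylphosphoranylidene)propanal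
Product: 10 methyl (2S,3S)-3-methyl-3-[(3E)-4-methyl-5-oxopent-3-en-1-yl]oxirane-2-carboxylate
Conditions: 9 (1.2 equiv), toluene, 80 °C
Reagents that add atoms: none
Why: Wittig olefination with a stabilised formyl ylide, which should give the (E)-2-methyl enal and stop there because the alpha-branched enal is far less reactive towards the ylide than the aliphatic aldehyde, while ester and oxirane are inert.

Step 6
Reactants: 11 3-methylbutanal
Product: 12 3-methyl-2-methylidenebutanal
Conditions: 37% aq. HCHO, pyrrolidine (10 mol%), EtCO2H (10 mol%), i-PrOH, 45 °C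
Reagents that add atoms: formaldehyde, C=O
Why: Mannich-type alpha-methylenation, in which the enamine of the aldehyde adds to formaldehyde and the amine is eliminated to give the 2-substituted acrolein.

Step 7
Reactants: 12 3-methyl-2-methylidenebutanal
Product: 13 3-methyl-2-methylidenebutan-1-ol
Conditions: NaBH4, CeCl3·7H2O, MeOH, 0 °C
Reagents that add atoms: none
Why: Luche reduction, in which NaBH4 in the presence of CeCl3 should deliver hydride 1,2 to the enal and leave the alkene.

Step 8
Reactants: 13 3-methyl-2-methylidenebutan-1-ol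
Product: 15 2-(chloromethyl)-3-methylbut-1-ene, via allylic mesylate 14 (not isolated)
Conditions: MsCl, 2,4,6-collidine, LiCl, DMF, 0 °C → rt
Reagents that add atoms: lithium chloride, [Li+].[Cl-]
Why: Sulfonylation followed by SN2 displacement with chloride, which is fast at a primary allylic carbon and cannot give a regioisomer because the allyl unit is symmetrical about its central carbon.

Step 9
Reactants: 10 methyl (2S,3S)-3-methyl-3-[(3E)-4-methyl-5-oxopent-3-en-1-yl]oxirane-2-carboxylate; 15 2-(chloromethyl)-3-methylbut-1-ene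
Product: 19 methyl (2S,3S)-3-[(3E,5R)-5-hydroxy-4,8-dimethyl-7-methylidenenon-3-en-1-yl]-3-methyloxirane-2-carboxylate, via 2-isopropylallylmagnesium chloride 16 (not isolated), via allylborane 17 (not isolated), via borinate ester 18 (not isolated)
Conditions: 15 (1.4 equiv), Mg, THF, 0 °C; (+)-Ipc2BCl [from (−)-α-pinene, 1.5 equiv], Et2O, −78 → 0 °C; 10, −78 °C; then 30% H2O2, aq. KH2PO4/Na2HPO4 (pH 7), MeOH, 0 °C
Reagents that add atoms: none
Why: Brown allylboration, in which the 2-substituted allylborane adds to the aldehyde through a closed six-membered chair transition state with the alkenyl group equatorial and the (1S,2R,3S,5S)-isopinocampheyl groups from (−)-α-pinene should direct attack to the face that gives the (R) carbinol at C12 (reagent control, in the sense expected for allyl and methallyl reagents of this series with alpha-branched enals), while ester and oxirane do not react at −78 °C.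

Step 10
Reactants: 19 methyl (2S,3S)-3-[(3E,5R)-5-hydroxy-4,8-dimethyl-7-methylidenenon-3-en-1-yl]-3-methyloxirane-2-carboxylate
Product: 20 methyl (2S,3S)-3-[(3E,5R)-5-{[tert-butyl(dimethyl)silyl]oxy}-4,8-dimethyl-7-methylidenenon-3-en-1-yl]-3-methyloxirane-2-carboxylate
Conditions: t-BuMe2SiCl, imidazole, DMF, rt
Reagents that add atoms: tert-butyldimethylsilyl chloride, CC(C)(C)[Si](C)(C)Cl
Why: Silyl ether formation with imidazole activation, which masks the C12 hydroxyl so that it can neither be sulfonylated in step 12 nor direct the Ti(Oi-Pr)4-mediated epoxidation in step 17.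

Step 11
Reactants: 20 methyl (2S,3S)-3-[(3E,5R)-5-{[tert-butyl(dimethyl)silyl]oxy}-4,8-dimethyl-7-methylidenenon-3-en-1-yl]-3-methyloxirane-2-carboxylate
Product: 21 {(2R,3S)-3-[(3E,5R)-5-{[tert-butyl(dimethyl)silyl]oxy}-4,8-dimethyl-7-methylidenenon-3-en-1-yl]-3-methyloxiran-2-yl}methanol
Conditions: i-Bu2AlH (2.2 equiv), CH2Cl2, −78 °C; aq. potassium sodium tartrate
Reagents that add atoms: none
Why: Hydride reduction of an ester to the primary alcohol, fast for an alpha-oxygenated ester at −78 °C where i-Bu2AlH should not open the oxirane, so that C6 keeps its configuration and only its descriptor changes from S to R with the new priorities.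

Step 12
Reactants: 21 {(2R,3S)-3-[(3E,5R)-5-{[tert-butyl(dimethyl)silyl]oxy}-4,8-dimethyl-7-methylidenenon-3-en-1-yl]-3-methyloxiran-2-yl}methanol
Product: 22 {(2R,3S)-3-[(3E,5R)-5-{[tert-butyl(dimethyl)silyl]oxy}-4,8-dimethyl-7-methylidenenon-3-en-1-yl]-3-methyloxiran-2-yl}methyl trifluoromethanesulfonate
Conditions: Tf2O, 2,6-lutidine, CH2Cl2, −78 °C; cold aq. NaHCO3 wash, used at once
Reagents that add atoms: trifluoromethanesulfonic anhydride, O=S(=O)(OS(=O)(=O)C(F)(F)F)C(F)(F)F
Why: O-Sulfonylation of the primary epoxy alcohol under buffered conditions at low temperature, which supplies a leaving group reactive enough for carbanion alkylation at −78 °C.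

Step 13
Reactants: 22 {(2R,3S)-3-[(3E,5R)-5-{[tert-butyl(dimethyl)silyl]oxy}-4,8-dimethyl-7-methylidenenon-3-en-1-yl]-3-methyloxiran-2-yl}methyl trifluoromethanesulfonate; 23 methyl acetoacetate
Product: 25 methyl 5-{(2R,3S)-3-[(3E,5R)-5-{[tert-butyl(dimethyl)silyl]oxy}-4,8-dimethyl-7-methylidenenon-3-en-1-yl]-3-methyloxiran-2-yl}-3-oxopentanoate, via acetoacetate dianion 24 (not isolated)
Conditions: 23 (2.5 equiv), NaH, THF, 0 °C; n-BuLi, 0 °C; 22, −78 → −40 °C; aq. NH4Cl
Reagents that add atoms: none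
Why: Gamma-alkylation of a beta-keto ester dianion by SN2 displacement, in which the terminal carbanion is the more nucleophilic site and should displace the primary triflate at C5 faster than it attacks the trisubstituted oxirane, so forming the C4–C5 bond.

Step 14
Reactants: 25 methyl 5-{(2R,3S)-3-[(3E,5R)-5-{[tert-butyl(dimethyl)silyl]oxy}-4,8-dimethyl-7-methylidenenon-3-en-1-yl]-3-methyloxiran-2-yl}-3-oxopentanoate
Product: 27 methyl (2Z)-3-[(diethoxyphosphoryl)oxy]-5-{(2R,3S)-3-[(3E,5R)-5-{[tert-butyl(dimethyl)silyl]oxy}-4,8-dimethyl-7-methylidenenon-3-en-1-yl]-3-methyloxiran-2-yl}pent-2-enoate, via sodium enolate 26 (not isolated)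
Conditions: NaH, Et2O, 0 °C; (EtO)2P(O)Cl, 0 °C → rt
Reagents that add atoms: diethyl chlorophosphate, CCOP(=O)(Cl)OCC
Why: O-Phosphorylation of a beta-keto ester enolate, which in ether is held as the sodium chelate between the two oxygens and should therefore be trapped as the (Z)-enol phosphate.

Step 15
Reactants: 27 methyl (2Z)-3-[(diethoxyphosphoryl)oxy]-5-{(2R,3S)-3-[(3E,5R)-5-{[tert-butyl(dimethyl)silyl]oxy}-4,8-dimethyl-7-methylidenenon-3-en-1-yl]-3-methyloxiran-2-yl}pent-2-enoate
Product: 28 methyl (2E)-5-{(2R,3S)-3-[(3E,5R)-5-{[tert-butyl(dimethyl)silyl]oxy}-4,8-dimethyl-7-methylidenenon-3-en-1-yl]-3-methyloxiran-2-yl}-3-methylpent-2-enoate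
Conditions: Me2CuLi (from MeLi and CuI), Et2O, −78 → −45 °C; aq. NH4Cl
Reagents that add atoms: lithium dimethylcuprate, [Li+].C[Cu-]C
Why: Substitution of a beta-phosphoryloxy enoate by Me2CuLi (conjugate addition–elimination), which replaces the phosphate by methyl with retention of the alkene geometry to give the (2E)-3-methyl enoate and should leave the trisubstituted oxirane and the allylic silyl ether untouched below −45 °C.

Step 16
Reactants: 28 methyl (2E)-5-{(2R,3S)-3-[(3E,5R)-5-{[tert-butyl(dimethyl)silyl]oxy}-4,8-dimethyl-7-methylidenenon-3-en-1-yl]-3-methyloxiran-2-yl}-3-methylpent-2-enoate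
Product: 29 (2E)-5-{(2R,3S)-3-[(3E,5R)-5-{[tert-butyl(dimethyl)silyl]oxy}-4,8-dimethyl-7-methylidenenon-3-en-1-yl]-3-methyloxiran-2-yl}-3-methylpent-2-en-1-ol
Conditions: i-Bu2AlH (2.5 equiv), CH2Cl2, −78 °C; aq. potassium sodium tartrate
Reagents that add atoms: none
Why: Hydride 1,2-reduction of an alpha,beta-unsaturated ester to the allylic alcohol, which at −78 °C changes neither the alkene geometry nor the oxirane.

Step 17
Reactants: 29 (2E)-5-{(2R,3S)-3-[(3E,5R)-5-{[tert-butyl(dimethyl)silyl]oxy}-4,8-dimethyl-7-methylidenenon-3-en-1-yl]-3-methyloxiran-2-yl}-3-methylpent-2-en-1-ol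
Product: 30 {(2R,3R)-3-[2-{(2R,3S)-3-[(3E,5R)-5-{[tert-butyl(dimethyl)silyl]oxy}-4,8-dimethyl-7-methylidenenon-3-en-1-yl]-3-methyloxiran-2-yl}ethyl]-3-methyloxiran-2-yl}methanol
Conditions: Ti(Oi-Pr)4 (10 mol%), D-(−)-diethyl tartrate (12 mol%), t-BuOOH, 4 Å molecular sieves, CH2Cl2, −20 °C
Reagents that add atoms: tert-butyl hydroperoxide, CC(C)(C)OO
Why: Sharpless asymmetric epoxidation, in which the complex formed from Ti(Oi-Pr)4 and D-(−)-diethyl tartrate binds the free primary allylic alcohol and delivers oxygen to the face of the (E)-C2=C3 alkene that gives the (2R,3R) oxirane (reagent control), while the C10=C11 and C14 methylidene alkenes carry no free hydroxyl and should not react.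

Step 18
Reactants: 30 {(2R,3R)-3-[2-{(2R,3S)-3-[(3E,5R)-5-{[tert-butyl(dimethyl)silyl]oxy}-4,8-dimethyl-7-methylidenenon-3-en-1-yl]-3-methyloxiran-2-yl}ethyl]-3-methyloxiran-2-yl}methanol
Product: 31 {(2R,3R)-3-[2-{(2R,3S)-3-[(3E,5R)-5-hydroxy-4,8-dimethyl-7-methylidenenon-3-en-1-yl]-3-methyloxiran-2-yl}ethyl]-3-methyloxiran-2-yl}methanol (CNP0156678.1)
Conditions: Bu4NF, AcOH (1 equiv), THF, 0 °C → rt
Reagents that add atoms: none
Why: Fluoride-mediated desilylation driven by the strong Si–F bond, run with acetic acid as buffer so that neither oxirane is opened and the 2,3-epoxy alcohol does not undergo epoxide migration.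

**Compound list**

1 | 3-methylcyclohex-2-en-1-one | CC1=CC(=O)CCC1 | starting material
2 | (1S,6S)-6-methyl-7-oxabicyclo[4.1.0]heptan-2-one | O=C1CCC[C@]2(C)O[C@@H]21 | intermediate
3 | lithium (1R,6S)-6-methyl-7-oxabicyclo[4.1.0]hept-2-en-2-olate (formed in the flask) | [Li+].[O-]C1=CCC[C@]2(C)O[C@@H]21 | intermediate
4 | trimethyl{[(1S,6S)-6-methyl-7-oxabicyclo[4.1.0]hept-2-en-2-yl]oxy}silane | C[Si](C)(C)OC1=CCC[C@]2(C)O[C@@H]21 | intermediate
5 | trimethylsilyl (2S,3S)-3-(3-hydroperoxy-3-methoxypropyl)-3-methyloxirane-2-carboxylate, both epimers at the peroxyacetal carbon (formed in the flask) | COC(OO)CC[C@]1(C)O[C@@H]1C(=O)O[Si](C)(C)C | intermediate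
6 | trimethylsilyl (2S,3S)-3-methyl-3-(3-oxopropyl)oxirane-2-carboxylate (formed in the flask) | O=CCC[C@]1(C)O[C@@H]1C(=O)O[Si](C)(C)C | intermediate
7 | (2S,3S)-3-methyl-3-(3-oxopropyl)oxirane-2-carboxylic acid | O=CCC[C@]1(C)O[C@@H]1C(=O)O | intermediate
8 | methyl (2S,3S)-3-methyl-3-(3-oxopropyl)oxirane-2-carboxylate | O=CCC[C@]1(C)O[C@@H]1C(=O)OC | intermediate
9 | 2-(triphenylphosphoranylidene)propanal | CC(C=O)=P(c1ccccc1)(c1ccccc1)c1ccccc1 | starting material
10 | methyl (2S,3S)-3-methyl-3-[(3E)-4-methyl-5-oxopent-3-en-1-yl]oxirane-2-carboxylate | O=C/C(C)=C/CC[C@]1(C)O[C@@H]1C(=O)OC | intermediate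
11 | 3-methylbutanal | CC(C)CC=O | starting material
12 | 3-methyl-2-methylidenebutanal | C=C(C=O)C(C)C | intermediate
13 | 3-methyl-2-methylidenebutan-1-ol | C=C(CO)C(C)C | intermediate
14 | 3-methyl-2-methylidenebutyl methanesulfonate (formed in the flask) | C=C(COS(C)(=O)=O)C(C)C | intermediate
15 | 2-(chloromethyl)-3-methylbut-1-ene | C=C(CCl)C(C)C | intermediate
16 | chloro(3-methyl-2-methylidenebutyl)magnesium (formed in the flask) | C=C(C[Mg]Cl)C(C)C | intermediate
17 | (3-methyl-2-methylidenebutyl)bis[(1S,2R,3S,5S)-2,6,6-trimethylbicyclo[3.1.1]heptan-3-yl]borane (formed in the flask) | C=C(CB([C@H]1C[C@H]2C[C@@H]([C@@H]1C)C2(C)C)[C@H]1C[C@H]2C[C@@H]([C@@H]1C)C2(C)C)C(C)C | intermediate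
18 | methyl (2S,3S)-3-[(3E,5R)-5-({bis[(1S,2R,3S,5S)-2,6,6-trimethylbicyclo[3.1.1]heptan-3-yl]boranyl}oxy)-4,8-dimethyl-7-methylidenenon-3-en-1-yl]-3-methyloxirane-2-carboxylate (formed in the flask) | C=C(C[C@@H](OB([C@H]1C[C@H]2C[C@@H]([C@@H]1C)C2(C)C)[C@H]1C[C@H]2C[C@@H]([C@@H]1C)C2(C)C)/C(C)=C/CC[C@]1(C)O[C@@H]1C(=O)OC)C(C)C | intermediate
19 | methyl (2S,3S)-3-[(3E,5R)-5-hydroxy-4,8-dimethyl-7-methylidenenon-3-en-1-yl]-3-methyloxirane-2-carboxylate | C=C(C[C@@H](O)/C(C)=C/CC[C@]1(C)O[C@@H]1C(=O)OC)C(C)C | intermediate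
20 | methyl (2S,3S)-3-[(3E,5R)-5-{[tert-butyl(dimethyl)silyl]oxy}-4,8-dimethyl-7-methylidenenon-3-en-1-yl]-3-methyloxirane-2-carboxylate | C=C(C[C@@H](O[Si](C)(C)C(C)(C)C)/C(C)=C/CC[C@]1(C)O[C@@H]1C(=O)OC)C(C)C | intermediate
21 | {(2R,3S)-3-[(3E,5R)-5-{[tert-butyl(dimethyl)silyl]oxy}-4,8-dimethyl-7-methylidenenon-3-en-1-yl]-3-methyloxiran-2-yl}methanol | C=C(C[C@@H](O[Si](C)(C)C(C)(C)C)/C(C)=C/CC[C@]1(C)O[C@@H]1CO)C(C)C | intermediate
22 | {(2R,3S)-3-[(3E,5R)-5-{[tert-butyl(dimethyl)silyl]oxy}-4,8-dimethyl-7-methylidenenon-3-en-1-yl]-3-methyloxiran-2-yl}methyl trifluoromethanesulfonate | C=C(C[C@@H](O[Si](C)(C)C(C)(C)C)/C(C)=C/CC[C@]1(C)O[C@@H]1COS(=O)(=O)C(F)(F)F)C(C)C | intermediate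
23 | methyl acetoacetate (methyl 3-oxobutanoate) | COC(=O)CC(C)=O | starting material
24 | lithium sodium dianion of methyl 3-oxobutanoate (formed in the flask) | [Li+].[Na+].[CH2-]C(=O)[CH-]C(=O)OC | intermediate
25 | methyl 5-{(2R,3S)-3-[(3E,5R)-5-{[tert-butyl(dimethyl)silyl]oxy}-4,8-dimethyl-7-methylidenenon-3-en-1-yl]-3-methyloxiran-2-yl}-3-oxopentanoate | C=C(C[C@@H](O[Si](C)(C)C(C)(C)C)/C(C)=C/CC[C@]1(C)O[C@@H]1CCC(=O)CC(=O)OC)C(C)C | intermediate
26 | sodium (Z)-enolate of 25 (formed in the flask) | C=C(C[C@@H](O[Si](C)(C)C(C)(C)C)/C(C)=C/CC[C@]1(C)O[C@@H]1CC/C([O-])=C/C(=O)OC)C(C)C.[Na+] | intermediate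
27 | methyl (2Z)-3-[(diethoxyphosphoryl)oxy]-5-{(2R,3S)-3-[(3E,5R)-5-{[tert-butyl(dimethyl)silyl]oxy}-4,8-dimethyl-7-methylidenenon-3-en-1-yl]-3-methyloxiran-2-yl}pent-2-enoate | C=C(C[C@@H](O[Si](C)(C)C(C)(C)C)/C(C)=C/CC[C@]1(C)O[C@@H]1CC/C(OP(=O)(OCC)OCC)=C/C(=O)OC)C(C)C | intermediate
28 | methyl (2E)-5-{(2R,3S)-3-[(3E,5R)-5-{[tert-butyl(dimethyl)silyl]oxy}-4,8-dimethyl-7-methylidenenon-3-en-1-yl]-3-methyloxiran-2-yl}-3-methylpent-2-enoate | C=C(C[C@@H](O[Si](C)(C)C(C)(C)C)/C(C)=C/CC[C@]1(C)O[C@@H]1CC/C(C)=C/C(=O)OC)C(C)C | intermediate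
29 | (2E)-5-{(2R,3S)-3-[(3E,5R)-5-{[tert-butyl(dimethyl)silyl]oxy}-4,8-dimethyl-7-methylidenenon-3-en-1-yl]-3-methyloxiran-2-yl}-3-methylpent-2-en-1-ol | C=C(C[C@@H](O[Si](C)(C)C(C)(C)C)/C(C)=C/CC[C@]1(C)O[C@@H]1CC/C(C)=C/CO)C(C)C | intermediate
30 | {(2R,3R)-3-[2-{(2R,3S)-3-[(3E,5R)-5-{[tert-butyl(dimethyl)silyl]oxy}-4,8-dimethyl-7-methylidenenon-3-en-1-yl]-3-methyloxiran-2-yl}ethyl]-3-methyloxiran-2-yl}methanol | C=C(C[C@@H](O[Si](C)(C)C(C)(C)C)/C(C)=C/CC[C@]1(C)O[C@@H]1CC[C@@]1(C)O[C@@H]1CO)C(C)C | intermediate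
31 | {(2R,3R)-3-[2-{(2R,3S)-3-[(3E,5R)-5-hydroxy-4,8-dimethyl-7-methylidenenon-3-en-1-yl]-3-methyloxiran-2-yl}ethyl]-3-methyloxiran-2-yl}methanol | C=C(C[C@@H](O)/C(C)=C/CC[C@]1(C)O[C@@H]1CC[C@@]1(C)O[C@@H]1CO)C(C)C | target

**Step count and risks**

Total step count: 18. Longest linear sequence: 15 steps (steps 1–5 and 9–18); the allyl fragment (steps 6–8) joins at step 9.

Steps most likely to fail:

1. Step 3. Three processes threaten it: decarboxylative opening of the free glycidic acid, acetal formation at the new aldehyde in acidic methanol, and oxygen-atom transfer to the enol ether in place of cleavage. The fallback sets out from 4 and comes back at 8, and it cuts the same C5–C10 bond by glycol-type fission so that the free acid never appears. Rubottom oxidation of 4 (m-CPBA, NaHCO3, CH2Cl2, 0 °C) should give (1S,6S)-6-methyl-3-[(trimethylsilyl)oxy]-7-oxabicyclo[4.1.0]heptan-2-one F1. Mild desilylation (citric acid, MeOH, 0 °C) then gives (1S,6S)-3-hydroxy-6-methyl-7-oxabicyclo[4.1.0]heptan-2-one F2. Cleavage of this alpha-hydroxy ketone with Pb(OAc)4 in MeOH/benzene at 0 °C delivers the methyl ester aldehyde 8 directly.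

2. Step 13. The dianion may open the oxirane or be alkylated on oxygen, the epoxy triflate may decompose before it is alkylated, and the keto ester enolate formed here and in step 14 may cyclise onto the oxirane. The fallback sets out from 22, comes back at 28 and replaces steps 13–15. Lithiated acetone N,N-dimethylhydrazone (LiN(i-Pr)2, THF, 0 → −78 °C) is alkylated by 22 to give 4-{(2R,3S)-3-[(3E,5R)-5-{[tert-butyl(dimethyl)silyl]oxy}-4,8-dimethyl-7-methylidenenon-3-en-1-yl]-3-methyloxiran-2-yl}butan-2-one N,N-dimethylhydrazone F3. Hydrolysis with aq. Cu(OAc)2 in THF gives 4-{(2R,3S)-3-[(3E,5R)-5-{[tert-butyl(dimethyl)silyl]oxy}-4,8-dimethyl-7-methylidenenon-3-en-1-yl]-3-methyloxiran-2-yl}butan-2-one F4. A Horner–Wadsworth–Emmons reaction with trimethyl phosphonoacetate and NaH in THF then gives enoate 28, with the (2E) isomer separated from the (2Z) isomer by chromatography.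

3. Step 9. Facial selectivity may be incomplete with the branched allyl reagent, and formation of the allylmagnesium chloride may be accompanied by homocoupling. The fallback sets out from 10 and 15, comes back at 19, and sets C12 by reduction instead of by C–C bond formation. Zinc-mediated Barbier allylation (Zn dust, THF/sat. aq. NH4Cl, 0 °C) should give methyl (2S,3S)-3-[(3E)-5-hydroxy-4,8-dimethyl-7-methylidenenon-3-en-1-yl]-3-methyloxirane-2-carboxylate F5 as both C12 epimers. Dess–Martin oxidation (NaHCO3, CH2Cl2, 0 °C) gives methyl (2S,3S)-3-[(3E)-4,8-dimethyl-7-methylidene-5-oxonon-3-en-1-yl]-3-methyloxirane-2-carboxylate F6. Corey–Bakshi–Shibata reduction with (S)-2-methyl-CBS-oxazaborolidine and catecholborane (toluene, −78 °C), with the alkenyl group acting as the large substituent, should then give the (12R) alcohol 19.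

**Further compounds**

F1 | step 3 | (1S,6S)-6-methyl-3-[(trimethylsilyl)oxy]-7-oxabicyclo[4.1.0]heptan-2-one (C3 epimers) | O=C1C(O[Si](C)(C)C)CC[C@]2(C)O[C@@H]21
F2 | step 3 | (1S,6S)-3-hydroxy-6-methyl-7-oxabicyclo[4.1.0]heptan-2-one (C3 epimers) | O=C1C(O)CC[C@]2(C)O[C@@H]21
F3 | step 13 | 4-{(2R,3S)-3-[(3E,5R)-5-{[tert-butyl(dimethyl)silyl]oxy}-4,8-dimethyl-7-methylidenenon-3-en-1-yl]-3-methyloxiran-2-yl}butan-2-one N,N-dimethylhydrazone | C=C(C[C@@H](O[Si](C)(C)C(C)(C)C)/C(C)=C/CC[C@]1(C)O[C@@H]1CCC(C)=NN(C)C)C(C)C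
F4 | step 13 | 4-{(2R,3S)-3-[(3E,5R)-5-{[tert-butyl(dimethyl)silyl]oxy}-4,8-dimethyl-7-methylidenenon-3-en-1-yl]-3-methyloxiran-2-yl}butan-2-one | C=C(C[C@@H](O[Si](C)(C)C(C)(C)C)/C(C)=C/CC[C@]1(C)O[C@@H]1CCC(C)=O)C(C)C
F5 | step 9 | methyl (2S,3S)-3-[(3E)-5-hydroxy-4,8-dimethyl-7-methylidenenon-3-en-1-yl]-3-methyloxirane-2-carboxylate (C12 epimers) | C=C(CC(O)/C(C)=C/CC[C@]1(C)O[C@@H]1C(=O)OC)C(C)C
F6 | step 9 | methyl (2S,3S)-3-[(3E)-4,8-dimethyl-7-methylidene-5-oxonon-3-en-1-yl]-3-methyloxirane-2-carboxylate | C=C(CC(=O)/C(C)=C/CC[C@]1(C)O[C@@H]1C(=O)OC)C(C)C
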